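**Strategy.** The target is cut at C6–C11. The chain C12–C11–C6–C7–C8–O, which runs from the hydroxymethyl carbon through the quaternary centre of the seven-membered ring into the cyclohexanone ring, is the atom pattern of an ester enolate Claisen product. The precursor is therefore an eleven-membered lactone joining the C12 carboxyl to O8 of a cyclohexenol whose C5 side chain already carries C1–C4. One Ireland–Claisen ring contraction forms C6–C11, the seven-membered carbocycle, the cis ring fusion and quaternary C11, and leaves a C7=C8 alkene. That alkene (as epoxide) and a C1=C2 enone then close the cyclobutane bond C4–C7.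

Key step: step 17

Numbering: core atoms follow the target SMILES order: C1 and C3 carbinols, C4 quaternary cyclobutane carbon, C5–C7 ring CH, C8 ketone, C9, C10 (CHMe), C11 quaternary, C12 hydroxymethyl.

Remark on the chemistry: the C1 ether is eliminated in step 20, C4 is enolised in step 22 and C11 of compounds 16–22 is enolised in step 17, so their earlier configurations (drawn as the Carroll and Felkin products) do not bear on the target.

Step 1
Reactants: 1 (R)-pulegone
Product: 2 pulegone oxide (both spiro epimers)
Conditions: H2O2 (30%), LiOH, MeOH, 0 → 25 °C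
Reagents that add atoms: hydrogen peroxide, OO
Why: Weitz–Scheffer nucleophilic epoxidation of the enone; the new spiro centre forms as a mixture, which is harmless because that carbon is rebuilt in step 2.

Step 2
Reactants: 2 pulegone oxide
Product: 3 (5R)-5-methyl-2-(phenylsulfanyl)cyclohexan-1-one (both C2 epimers)
Conditions: PhSH, NaH (cat.), THF, 65 °C
Reagents that add atoms: thiophenol, Sc1ccccc1
Why: thiolate opening of the α,β-epoxy ketone at the ring carbon and retro-aldol loss of acetone should give the α-sulfanyl ketone without touching the methyl-bearing centre.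

Step 3
Reactants: 3 (5R)-5-methyl-2-(phenylsulfanyl)cyclohexan-1-one
Product: 5 (R)-5-methylcyclohex-2-en-1-one, via sulfoxide 4 (not isolated)
Conditions: mCPBA, CH2Cl2, −78 °C; then CaCO3, toluene, 110 °C
Reagents that add atoms: none
Why: sulfide oxidation and thermal syn-elimination (sulfoxide pyrolysis) can place the alkene only on the side away from the carbonyl, giving the enone with core C10 intact.

Step 4
Reactants: 6 (E)-but-2-en-1-ol
Product: 7 (E)-but-2-en-1-yl 1H-imidazole-1-carboxylate
Conditions: 1,1'-carbonyldiimidazole, CH2Cl2, 0 → 25 °C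
Reagents that add atoms: 1,1'-carbonyldiimidazole, O=C(n1ccnc1)n1ccnc1
Why: acyl transfer from carbonyldiimidazole to the primary alcohol gives an imidazole carbamate, a reagent that acylates enolates at carbon.

Step 5
Reactants: 5 (R)-5-methylcyclohex-2-en-1-one; 7 (E)-but-2-en-1-yl 1H-imidazole-1-carboxylate
Product: 8 crotyl β-keto ester (ester on core C5, trans to the methyl)
Conditions: LiN(iPr)2, THF, −78 °C; then 7, BF3·OEt2, −78 °C; aq. NH4Cl
Reagents that add atoms: none
Why: kinetic deprotonation of the enone at its saturated α-carbon (core C5) and Claisen-type C-acylation should give the β-keto ester, whose epimerisable ester group settles trans to the C10 methyl.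

Step 6
Reactants: 8 crotyl β-keto ester
Product: 10 (5R,6R)-6-[(2S)-but-3-en-2-yl]-5-methylcyclohex-2-en-1-one, via β-keto acid 9 (not isolated)
Conditions: mesitylene, 165 °C
Reagents that add atoms: none
Why: Carroll rearrangement; the hydrogen-bonded ester enol rearranges through a chair [3,3] transition state on the face away from the C10 methyl, so the (E)-alkene geometry sets C4, and decarboxylation with equilibration leaves the C5 chain trans to the methyl.

Step 7
Reactants: 10 (5R,6R)-6-[(2S)-but-3-en-2-yl]-5-methylcyclohex-2-en-1-one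
Product: 11 epoxy ketone (oxirane at C7–C8)
Conditions: H2O2 (30%), NaOH, MeOH, 0 °C
Reagents that add atoms: hydrogen peroxide, OO
Why: Weitz–Scheffer epoxidation; hydroperoxide adds axially to C8 anti to the C10 methyl, as nucleophiles do with 5-substituted cyclohexenones, so the oxirane lies cis to the C5 chain, and the isolated vinyl group is inert.

Step 8
Reactants: 11 epoxy ketone
Product: 12 cyclohexenol (C8 hydroxyl cis to the C5 chain)
Conditions: N2H4·H2O, AcOH (cat.), MeOH, 0 → 25 °C
Reagents that add atoms: none
Why: Wharton transposition; the epoxy hydrazone loses N2 to give the C6=C7 alkene and the C8 alcohol, which keeps the configuration of the epoxide C–O bond.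

Step 9
Reactants: 12 cyclohexenol
Product: 13 benzoate of 12
Conditions: BzCl, pyridine, DMAP (cat.), CH2Cl2, 0 → 25 °C
Reagents that add atoms: benzoyl chloride, O=C(Cl)c1ccccc1
Why: standard acylation; a benzoate has no α-hydrogen, should survive the enolisation and Lewis acid steps, and is removed together with the methyl ester in step 15.

Step 10
Reactants: 13 benzoate of 12
Product: 14 methyl ketone benzoate (C3 ketone)
Conditions: PdCl2 (10 mol%), CuCl, O2 (1 atm), DMF/H2O, 25 °C
Reagents that add atoms: water, O
Why: Tsuji–Wacker oxidation converts the terminal vinyl group into the C3 methyl ketone with Markovnikov selectivity, while the 1,2-disubstituted ring alkene reacts far more slowly.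

Step 11
Reactants: 15 methyl (S)-3-hydroxy-2-methylpropanoate
Product: 16 methyl (S)-2-methyl-3-oxopropanoate
Conditions: Dess–Martin periodinane, NaHCO3, CH2Cl2, 0 °C; used at once
Reagents that add atoms: none
Why: buffered Dess–Martin oxidation gives the configurationally labile formyl ester, which is used cold and unpurified.

Step 12
Reactants: 14 methyl ketone benzoate; 16 methyl (S)-2-methyl-3-oxopropanoate
Product: 18 aldol adduct (C1 hydroxyl syn to C11 methyl), via silyl enol ether 17 (not isolated)
Conditions: LiN(SiMe3)2, Me3SiCl, THF, −78 °C; then 16, BF3·OEt2, CH2Cl2, −78 °C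
Reagents that add atoms: none
Why: Mukaiyama aldol addition; the kinetic methyl-side silyl enol ether adds to the BF3-activated aldehyde under non-basic conditions (the acidic formyl ester would quench a metal enolate), and Felkin–Anh control should give the 1,11-syn adduct.

Step 13
Reactants: 18 aldol adduct
Product: 19 C1 tert-butyldimethylsilyl ether
Conditions: t-BuMe2SiOTf, 2,6-lutidine, CH2Cl2, −78 °C
Reagents that add atoms: tert-butyldimethylsilyl triflate, CC(C)(C)[Si](C)(C)OS(=O)(=O)C(F)(F)F
Why: silylation of the secondary alcohol at low temperature blocks retro-aldol cleavage and masks the hydroxyl for the lactonisation and the enolate chemistry.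

Step 14
Reactants: 19 C1 tert-butyldimethylsilyl ether
Product: 20 C3 dioxolane
Conditions: Me3SiOCH2CH2OSiMe3, Me3SiOTf (cat.), CH2Cl2, −78 → −20 °C
Reagents that add atoms: 1,2-bis(trimethylsilyloxy)ethane, C[Si](C)(C)OCCO[Si](C)(C)C
Why: Noyori ketalisation masks the C3 ketone under aprotic conditions that leave the β-silyloxy group, both esters and the alkene untouched, so that only C11 can be enolised in step 17.

Step 15
Reactants: 20 C3 dioxolane
Product: 21 hydroxy acid (C8 hydroxyl and C12 carboxyl free)
Conditions: LiOH, THF/MeOH/H2O, 40 °C; then aq. HCl to pH 4, 0 °C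
Reagents that add atoms: lithium hydroxide, [Li+].[OH-]
Why: saponification cleaves the methyl ester and the benzoate in one operation, and the silyl ether and ketal are stable to base and to the brief mild acidification.

Step 16
Reactants: 21 hydroxy acid
Product: 22 bridged eleven-membered lactone
Conditions: 2-methyl-6-nitrobenzoic anhydride, DMAP, Et3N, CH2Cl2 (1 mM, slow addition), 40 °C
Reagents that add atoms: none
Why: Shiina macrolactonisation under high dilution; the cis relation of O8 and the C5 chain lets the seven-atom tether span one face of the cyclohexene, and no new stereocentre is formed.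

Step 17
Reactants: 22 bridged eleven-membered lactone
Product: 25 cis-fused bicyclo[5.4.0]undecene C12 acid, via silyl ketene acetal 23 (not isolated), via trimethylsilyl ester 24 (not isolated)
Conditions: KN(SiMe3)2, Me3SiCl/Et3N (premixed), THF–toluene, −78 °C; then 80 °C; then aq. citric acid/MeOH, 25 °C
Reagents that add atoms: none
Why: Ireland–Claisen rearrangement: KN(SiMe3)2 removes H11 in the presence of Me3SiCl, so the lactone enolate is trapped at −78 °C as ketene acetal 23 before the C1 silyloxy group can be expelled, and on warming 23 undergoes a concerted suprafacial [3,3] shift in which O–C8 breaks, C6–C11 forms and the alkene moves to C7=C8. The closest known reaction type is the ester enolate Claisen ring contraction of macrocyclic allylic lactones to 2-alkenylcycloalkanecarboxylic acids. The seven-membered ring (C1–C6 and C11) closes by transannular C6–C11 bonding inside the eleven-membered ring through a boat-like six-centre transition state, which removes four atoms from the ring. C6 is set by chirality transfer from C8, because the new bond forms on the cyclohexene face that carried O8, which is also the face of the C5 chain, hence the cis fusion. C11 is set by the ketene acetal geometry: the bridged medium ring should allow only the isomer with C1 and the ring oxygen cis, and in the boat this puts C12 on the side of C7 and the C11 methyl outside. The step needs enolisation without β-elimination and a single ketene acetal geometry; the internal silyl quench at low temperature and the ring constraint are meant to secure them.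

Step 18
Reactants: 25 cis-fused bicyclo[5.4.0]undecene C12 acid
Product: 26 C12 primary alcohol
Conditions: LiAlH4, THF, 0 → 65 °C
Reagents that add atoms: none
Why: hydride reduction of the hindered acid gives the neopentyl alcohol; silyl ether, ketal and alkene are inert.

Step 19
Reactants: 26 C12 primary alcohol
Product: 27 C12 tert-butyldiphenylsilyl ether
Conditions: t-BuPh2SiCl, imidazole, DMAP (cat.), DMF, 40 °C
Reagents that add atoms: tert-butyl(chloro)diphenylsilane, CC(C)(C)[Si](Cl)(c1ccccc1)c1ccccc1
Why: silylation of the primary alcohol gives an acid- and base-stable ether whose bulk later shields one face of C1.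

Step 20
Reactants: 27 C12 tert-butyldiphenylsilyl ether
Product: 29 bicyclic C1=C2 enone, via β-silyloxy ketone 28 (not isolated)
Conditions: TsOH·H2O (cat.), acetone/H2O, 25 °C; then DBU, toluene, 60 °C
Reagents that add atoms: water, O
Why: acid-catalysed ketal hydrolysis followed by E1cB elimination of the C1 silyloxy group gives the enone, which leaves C4–H as the only enolisable position of the C3 ketone because C11 carries no hydrogen.

Step 21
Reactants: 29 bicyclic C1=C2 enone
Product: 30 C7–C8 epoxide
Conditions: mCPBA, NaHCO3, CH2Cl2, 0 °C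
Reagents that add atoms: 3-chloroperbenzoic acid, OOC(=O)c1cccc(Cl)c1
Why: Prilezhaev epoxidation attacks the electron-richer C7=C8 alkene rather than the enone and should come from the convex face anti to the C6–C11 bond, placing the oxirane opposite the C5–C4 bond.

Step 22
Reactants: 30 C7–C8 epoxide
Product: 31 tricyclic hydroxy enone (C4–C7 bond, C8 hydroxyl)
Conditions: LiN(SiMe3)2, THF, −78 → 45 °C; aq. NH4Cl
Reagents that add atoms: none
Why: intramolecular enolate alkylation by an epoxide (4-exo-tet, the mode of the Stork epoxynitrile cyclisation); the only possible enolate (C4) opens the oxirane at C7 with inversion in the trans-diaxial Fürst–Plattner sense, which forms the cyclobutane, fixes quaternary C4 by the ring constraint and leaves the C8 alkoxide.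

Step 23
Reactants: 31 tricyclic hydroxy enone
Product: 32 tricyclic enedione (C8 ketone)
Conditions: Dess–Martin periodinane, NaHCO3, CH2Cl2, 25 °C
Reagents that add atoms: none
Why: Dess–Martin oxidation of the secondary alcohol gives the C8 ketone, whose C7 neighbour is a bridgehead that cannot enolise or epimerise.

Step 24
Reactants: 32 tricyclic enedione
Product: 34 C1 β-hydroxy ketone, via C1 pinacol boronate 33 (not isolated)
Conditions: B2pin2, CuCl (5 mol%), DPEphos, NaOtBu (cat.), MeOH, THF, 25 °C; then NaBO3·4H2O, THF/H2O, 25 °C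
Reagents that add atoms: sodium perborate, O=BO[O-].[Na+]
Why: CuCl-catalysed conjugate borylation followed by oxidation with retention; the copper–boryl should add to C1 on the enone face anti to the bulky C12 silyloxymethyl group, so the hydroxyl ends cis to the C11 methyl.

Step 25
Reactants: 34 C1 β-hydroxy ketone
Product: 35 C1,C3 trans-diol
Conditions: Me4NBH(OAc)3, MeCN/AcOH, −30 °C
Reagents that add atoms: none
Why: Evans–Saksena reduction; the C1 alkoxyborohydride delivers hydride to C3 on the face of the C1 oxygen, giving the 1,3-anti diol, and the unactivated C8 ketone is not reduced.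

Step 26
Reactants: 35 C1,C3 trans-diol; 36 angelic acid (two equivalents enter the product)
Product: 38 C1,C3-diangelate, via mixed anhydride 37 (not isolated)
Conditions: 36 (6 equiv), 2,4,6-trichlorobenzoyl chloride (6 equiv), Et3N, toluene, 25 °C; then 35, toluene, 80 °C
Reagents that add atoms: angelic acid as second equivalent, C/C=C(/C)C(=O)O
Why: Yamaguchi-type esterification in which two equivalents of the angelic 2,4,6-trichlorobenzoic mixed anhydride, used in excess and without a nucleophilic catalyst, should acylate both hindered secondary hydroxyls (C1 and C3) while avoiding Z to E isomerisation to tiglate.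

Step 27
Reactants: 38 C1,C3-diangelate
Product: 39 target CNP0287707.1
Conditions: HF·pyridine, pyridine/THF, 0 → 25 °C
Reagents that add atoms: none
Why: fluoride-mediated desilylation under mildly acidic conditions frees the C12 hydroxyl without acyl migration or enoate isomerisation.

**Compound list**

1 | (R)-pulegone | C[C@@H]1CCC(=C(C)C)C(=O)C1 | starting material
2 | pulegone oxide, (6R)-2,2,6-trimethyl-1-oxaspiro[2.5]octan-4-one, both spiro epimers | C[C@@H]1CCC2(OC2(C)C)C(=O)C1 | intermediate
3 | (5R)-5-methyl-2-(phenylsulfanyl)cyclohexan-1-one, both C2 epimers | C[C@@H]1CCC(Sc2ccccc2)C(=O)C1 | intermediate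
4 | (5R)-5-methyl-2-(phenylsulfinyl)cyclohexan-1-one | C[C@@H]1CCC(S(=O)c2ccccc2)C(=O)C1 | intermediate
5 | (R)-5-methylcyclohex-2-en-1-one | C[C@@H]1CC=CC(=O)C1 | intermediate
6 | (E)-but-2-en-1-ol | C/C=C/CO | starting material
7 | (E)-but-2-en-1-yl 1H-imidazole-1-carboxylate | C/C=C/COC(=O)n1ccnc1 | intermediate
8 | (E)-but-2-en-1-yl 6-methyl-2-oxocyclohex-3-ene-1-carboxylate, ester (on core C5) trans to the methyl | O=C1C=CC[C@@H](C)[C@@H]1C(=O)OC/C=C/C | intermediate
9 | 1-(but-3-en-2-yl)-6-methyl-2-oxocyclohex-3-ene-1-carboxylic acid, butenyl trans to the methyl | O=C1C=CC[C@@H](C)[C@]1(C(=O)O)[C@@H](C)C=C | intermediate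
10 | (5R,6R)-6-[(2S)-but-3-en-2-yl]-5-methylcyclohex-2-en-1-one | O=C1C=CC[C@@H](C)[C@@H]1[C@@H](C)C=C | intermediate
11 | 2,3-epoxide of 10, oxirane trans to the methyl and cis to the butenyl group | O=C1[C@@H]2O[C@@H]2C[C@@H](C)[C@@H]1[C@@H](C)C=C | intermediate
12 | 4-(but-3-en-2-yl)-5-methylcyclohex-2-en-1-ol, hydroxyl (C8) cis to the side chain (C5) and trans to the methyl (C10) | O[C@H]1C=C[C@@H]([C@@H](C)C=C)[C@H](C)C1 | intermediate
13 | benzoate of 12 | O=C(O[C@H]1C=C[C@@H]([C@@H](C)C=C)[C@H](C)C1)c1ccccc1 | intermediate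
14 | 5-methyl-4-(3-oxobutan-2-yl)cyclohex-2-en-1-yl benzoate, ring configuration as in 12 | O=C(O[C@H]1C=C[C@@H]([C@@H](C)C(C)=O)[C@H](C)C1)c1ccccc1 | intermediate
15 | methyl (S)-3-hydroxy-2-methylpropanoate | C[C@@H](CO)C(=O)OC | starting material
16 | methyl (S)-2-methyl-3-oxopropanoate | C[C@@H](C=O)C(=O)OC | intermediate
17 | methyl-side trimethylsilyl enol ether of 14 (C2=C3) | O=C(O[C@H]1C=C[C@@H]([C@@H](C)C(=C)O[Si](C)(C)C)[C@H](C)C1)c1ccccc1 | intermediate
18 | methyl 6-[4-(benzoyloxy)-6-methylcyclohex-2-en-1-yl]-3-hydroxy-2-methyl-5-oxoheptanoate, 2,3-syn (C11, C1) | O=C(O[C@H]1C=C[C@@H]([C@@H](C)C(=O)C[C@@H](O)[C@@H](C(=O)OC)C)[C@H](C)C1)c1ccccc1 | intermediate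
19 | 3-O-tert-butyldimethylsilyl ether of 18 (C1 ether) | O=C(O[C@H]1C=C[C@@H]([C@@H](C)C(=O)C[C@@H](O[Si](C)(C)C(C)(C)C)[C@@H](C(=O)OC)C)[C@H](C)C1)c1ccccc1 | intermediate
20 | ethylene ketal of 19 at C3 (1,3-dioxolane) | O=C(O[C@H]1C=C[C@@H]([C@@H](C)C2(OCCO2)C[C@@H](O[Si](C)(C)C(C)(C)C)[C@@H](C(=O)OC)C)[C@H](C)C1)c1ccccc1 | intermediate
21 | hydroxy acid from 20: C8 hydroxyl and C12 carboxyl free, C1 silyl ether and C3 dioxolane kept | O[C@H]1C=C[C@@H]([C@@H](C)C2(OCCO2)C[C@@H](O[Si](C)(C)C(C)(C)C)[C@@H](C(=O)O)C)[C@H](C)C1 | intermediate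
22 | bridged eleven-membered lactone joining C12 to O8 of the cyclohexenol (C1 silyl ether, C3 dioxolane) | O=C1O[C@H]2C=C[C@@H]([C@@H](C)C3(OCCO3)C[C@@H](O[Si](C)(C)C(C)(C)C)[C@@H]1C)[C@H](C)C2 | intermediate
23 | trimethylsilyl ketene acetal of 22, C1 and ring oxygen cis on C11=C12 | O1[C@H]2C=C[C@@H]([C@@H](C)C3(OCCO3)C[C@@H](O[Si](C)(C)C(C)(C)C)/C(C)=C1/O[Si](C)(C)C)[C@H](C)C2 | intermediate
24 | trimethylsilyl ester of 25 | CC(C)(C)[Si](C)(C)O[C@@H]1CC2(OCCO2)[C@H](C)[C@@H]3[C@@H](C=CC[C@H]3C)[C@@]1(C)C(=O)O[Si](C)(C)C | intermediate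
25 | cis-fused bicyclo[5.4.0]undec-7-ene C12 acid (C1 silyl ether, C3 dioxolane, C11 quaternary) | CC(C)(C)[Si](C)(C)O[C@@H]1CC2(OCCO2)[C@H](C)[C@@H]3[C@@H](C=CC[C@H]3C)[C@@]1(C)C(=O)O | intermediate
26 | C12 primary alcohol from 25 | CC(C)(C)[Si](C)(C)O[C@@H]1CC2(OCCO2)[C@H](C)[C@@H]3[C@@H](C=CC[C@H]3C)[C@@]1(C)CO | intermediate
27 | C12 tert-butyldiphenylsilyl ether of 26 | CC(C)(C)[Si](C)(C)O[C@@H]1CC2(OCCO2)[C@H](C)[C@@H]3[C@@H](C=CC[C@H]3C)[C@@]1(C)CO[Si](c1ccccc1)(c1ccccc1)C(C)(C)C | intermediate
28 | C3 ketone from 27 (β-silyloxy ketone) | CC(C)(C)[Si](C)(C)O[C@@H]1CC(=O)[C@H](C)[C@@H]2[C@@H](C=CC[C@H]2C)[C@@]1(C)CO[Si](c1ccccc1)(c1ccccc1)C(C)(C)C | intermediate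
29 | bicyclic enone: C1=C2 conjugated with the C3 ketone, C7=C8 alkene, C12 silyl ether | C1=CC(=O)[C@H](C)[C@@H]2[C@@H](C=CC[C@H]2C)[C@@]1(C)CO[Si](c1ccccc1)(c1ccccc1)C(C)(C)C | intermediate
30 | C7–C8 epoxide of 29, oxirane anti to the C6–C11 and C5–C4 bonds | C1=CC(=O)[C@H](C)[C@@H]2[C@@H]([C@H]3O[C@H]3C[C@H]2C)[C@@]1(C)CO[Si](c1ccccc1)(c1ccccc1)C(C)(C)C | intermediate
31 | tricyclic hydroxy enone: C4–C7 cyclobutane bond, C8 alcohol, C1=C2–C3=O enone | C1=CC(=O)[C@]2(C)[C@@H]3[C@@H]([C@H]2[C@@H](O)C[C@H]3C)[C@@]1(C)CO[Si](c1ccccc1)(c1ccccc1)C(C)(C)C | intermediate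
32 | tricyclic enedione (C3 and C8 ketones) | C1=CC(=O)[C@]2(C)[C@@H]3[C@@H]([C@H]2C(=O)C[C@H]3C)[C@@]1(C)CO[Si](c1ccccc1)(c1ccccc1)C(C)(C)C | intermediate
33 | C1 pinacol boronate of the C3,C8-dione, boron cis to the C11 methyl | CC1(C)OB(OC1(C)C)[C@@H]1CC(=O)[C@]2(C)[C@@H]3[C@@H]([C@H]2C(=O)C[C@H]3C)[C@@]1(C)CO[Si](c1ccccc1)(c1ccccc1)C(C)(C)C | intermediate
34 | C1 β-hydroxy ketone (C3 and C8 ketones), hydroxyl cis to the C11 methyl | O[C@@H]1CC(=O)[C@]2(C)[C@@H]3[C@@H]([C@H]2C(=O)C[C@H]3C)[C@@]1(C)CO[Si](c1ccccc1)(c1ccccc1)C(C)(C)C | intermediate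
35 | C1,C3 trans-diol (C8 ketone, C12 silyl ether) | O[C@@H]1C[C@@H](O)[C@]2(C)[C@@H]3[C@@H]([C@H]2C(=O)C[C@H]3C)[C@@]1(C)CO[Si](c1ccccc1)(c1ccccc1)C(C)(C)C | intermediate
36 | angelic acid, (Z)-2-methylbut-2-enoic acid | C/C=C(/C)C(=O)O | starting material
37 | angelic 2,4,6-trichlorobenzoic anhydride | C/C=C(/C)C(=O)OC(=O)c1c(Cl)cc(Cl)cc1Cl | intermediate
38 | C1,C3-diangelate C12 tert-butyldiphenylsilyl ether | C/C=C(/C)C(=O)O[C@@H]1C[C@@H](OC(=O)/C(C)=C\C)[C@]2(C)[C@@H]3[C@@H]([C@H]2C(=O)C[C@H]3C)[C@@]1(C)CO[Si](c1ccccc1)(c1ccccc1)C(C)(C)C | intermediate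
39 | CNP0287707.1 | C/C=C(/C)C(=O)O[C@@H]1C[C@@H](OC(=O)/C(C)=C\C)[C@]2(C)[C@@H]3[C@@H]([C@H]2C(=O)C[C@H]3C)[C@@]1(C)CO | target

**Totals.** Total step count: 27. Longest linear sequence: 25 steps (1–3, 5–10, 12–27).

**Steps most likely to fail**

Step 17, ring-contracting Ireland–Claisen rearrangement. What may go wrong: β-elimination of the C1 silyloxy group before the enolate is silylated, formation of the other ketene acetal geometry and hence the C11 epimer, or a transition state too strained to rearrange. The fallback makes the C6–C11 bond by an open-chain Claisen rearrangement and closes the seven-membered ring by aldol condensation, which also removes the dependence on the medium-ring lactonisation of step 16. It sets out from cyclohexenol 12 and comes back at enone 29. Esterification of 12 with 3,3-dimethoxy-2-methylpropanoic acid (DCC, DMAP, CH2Cl2) would give the acetal ester F1, either C11 epimer serving. Ireland–Claisen rearrangement (KN(SiMe3)2, Me3SiCl, THF, −78 → 60 °C, aqueous work-up) should give the acid F2, with C6 again set by transfer from C8; C11 epimers, if formed, would be separated here. LiAlH4 would give the alcohol F3 and t-BuPh2SiCl/imidazole the silyl ether F4. Tsuji–Wacker oxidation (PdCl2, CuCl, O2, DMF/H2O) of the vinyl group would give the methyl ketone F5. Acetal hydrolysis (TsOH·H2O, acetone/H2O) would give the keto aldehyde F6, and KOH in MeOH should condense C2 with the non-enolisable C1 aldehyde and dehydrate to the cycloheptenone 29.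

Step 22, cyclobutane closure. What may go wrong: O-alkylation of the enolate to a six-membered enol ether, attack at C8 instead of C7, or no reaction of the lithium enolate with the oxirane. The fallback replaces the basic enolate by a silyl dienol ether under Lewis acid activation, where only carbon can act as nucleophile. It sets out from epoxide 30 and comes back at alcohol 31. LiN(iPr)2 and Me3SiCl (THF, −78 °C) would give the silyl dienol ether F7. TiCl4 in CH2Cl2 at −78 °C should then activate the oxirane for a Mukaiyama-type intramolecular opening at C7, and aqueous work-up would return 31.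

Step 24, hydroxylation of C1. What may go wrong: poor facial selectivity of the copper–boryl addition, since the two faces of C1 differ only in the C11 substituents, giving C1 epimers of 34. The fallback sets C1 by hydroxyl-directed hydride delivery instead of steric approach control. It sets out from 34 (epimer mixture) and comes back at diol 35. Dess–Martin oxidation would give the trione F8, and HF·pyridine the hydroxy trione F9. With Me4NBH(OAc)3 (MeCN/AcOH, −30 °C) the C12 hydroxyl should deliver hydride to C1 on the face of the hydroxymethyl group, and the new C1 hydroxyl should then direct the C3 reduction, giving the triol F10. t-BuPh2SiCl and imidazole (1 equiv, 0 °C) would silylate only the primary hydroxyl and return 35.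

**Further compounds**

F1 | step 17 | 3,3-dimethoxy-2-methylpropanoate ester of 12 (C11 epimers) | COC(OC)C(C)C(=O)O[C@H]1C=C[C@@H]([C@@H](C)C=C)[C@H](C)C1
F2 | step 17 | open-chain Claisen acid: C6–C11 bond, C11 bearing methyl, carboxyl and dimethoxymethyl | OC(=O)[C@@](C)(C(OC)OC)[C@@H]1C=CC[C@@H](C)[C@@H]1[C@@H](C)C=C
F3 | step 17 | C12 alcohol from F2 | OC[C@@](C)(C(OC)OC)[C@@H]1C=CC[C@@H](C)[C@@H]1[C@@H](C)C=C
F4 | step 17 | C12 tert-butyldiphenylsilyl ether of F3 | CC(C)(C)[Si](c1ccccc1)(c1ccccc1)OC[C@@](C)(C(OC)OC)[C@@H]1C=CC[C@@H](C)[C@@H]1[C@@H](C)C=C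
F5 | step 17 | C3 methyl ketone from F4 | CC(C)(C)[Si](c1ccccc1)(c1ccccc1)OC[C@@](C)(C(OC)OC)[C@@H]1C=CC[C@@H](C)[C@@H]1[C@@H](C)C(C)=O
F6 | step 17 | keto aldehyde (C1 aldehyde, C3 methyl ketone) | CC(C)(C)[Si](c1ccccc1)(c1ccccc1)OC[C@@](C)(C=O)[C@@H]1C=CC[C@@H](C)[C@@H]1[C@@H](C)C(C)=O
F7 | step 22 | trimethylsilyl dienol ether of 30 (C3=C4 enol ether, C1=C2 alkene) | C1=CC(O[Si](C)(C)C)=C(C)[C@@H]2[C@@H]([C@H]3O[C@H]3C[C@H]2C)[C@@]1(C)CO[Si](c1ccccc1)(c1ccccc1)C(C)(C)C
F8 | step 24 | tricyclic C1,C3,C8-trione C12 silyl ether | O=C1CC(=O)[C@]2(C)[C@@H]3[C@@H]([C@H]2C(=O)C[C@H]3C)[C@@]1(C)CO[Si](c1ccccc1)(c1ccccc1)C(C)(C)C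
F9 | step 24 | tricyclic C1,C3,C8-trione with free C12 hydroxyl | O=C1CC(=O)[C@]2(C)[C@@H]3[C@@H]([C@H]2C(=O)C[C@H]3C)[C@@]1(C)CO
F10 | step 24 | C1,C3,C12-triol C8 ketone | O[C@@H]1C[C@@H](O)[C@]2(C)[C@@H]3[C@@H]([C@H]2C(=O)C[C@H]3C)[C@@]1(C)CO
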